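## Structural features

Betaethrin E is made of two benzene rings joined by one ether oxygen. It has no further ring and no stereocenter, so no stereocenters stand next to each other and every problem is one of regiochemistry and protecting-group order. Ring B (C1 CO2Me, C2 OH, C4 CH3, C6 O-aryl) is a 2,6-dioxygenated methyl benzoate with the methyl group para to the ester. Ring A (C1' ether oxygen, C2' OH, C4' OCH3, C6' CH2O-palmitoyl) is a methoxycatechol in which the oxygen next to the side chain carries ring B. Both carbons of the bridge (C6 and C1') have two ortho substituents, so the diaryl ether is tetra-ortho-substituted and a poor candidate for copper- or palladium-mediated coupling. The fragile groups are the benzylic palmitate (base, hydrogenolysis), the methyl salicylate, the oxidisable ring A, and the free C2' phenol. Under base that phenol can attack the ester-activated C6 of ring B and move the aryl group to the other catechol oxygen (Smiles shift). The real difficulty is to form the crowded C6–O–C1' bridge on the correct oxygen, to place a carboxyl carbon at C1 between two oxygens, and to acylate one primary alcohol beside two phenols. Ring B offers a vicinal pair, C6 bearing a heteroatom and C1 bearing carbon, with a third oxygen on C2 on the far side of C1. An aryne spanning C1 and C6, polarised by the C2 alkoxy group, would accept an oxygen nucleophile at C6 and a carbon electrophile at C1 in one operation.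

## Logic of the disconnections

**27 to 25 and 26.** The acyl–oxygen bond of the benzylic ester is cut first. The sixteen-carbon chain is the part most sensitive to base and hydrogenolysis and plays no role in building the core, so it should arrive last. The cut leaves a compact triol and a commodity acid. The forward step must acylate one primary alcohol beside two phenols without base, because base at the C2' hydroxyl could start a Smiles shift.

**25 to 24.** Three O–CH2 acetal bonds are cut, two on phenolic oxygens (C2, C2') and one on the benzylic oxygen. All three hydroxyls must be masked during an anionic coupling, and one kind of group allows one acidic unmasking. The forward step needs acid that spares the methyl ester and a medium that traps the released formaldehyde equivalents before they alkylate ring A.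

**24 to 18, 9 and 19.** Two bonds on neighbouring carbons of ring B are cut together: the C6–O ether bond and the C1–carboxyl bond (the ester O–CH3 bond goes with them). 9 is the latent form of 21. This is the largest simplification of the route, since the crowded ether and the carboxyl between two oxygens are formed in one flask from two fragments of similar size and a one-carbon unit. The forward step demands addition of oxygen at C6 only, carboxylation of 22 instead of protonation, and absence of any proton donor. For that reason 18 enters as its preformed salt 20, made with a hydride base so that the only by-product is a gas. The benzylic oxygen of 18 stays an acetal so that 20 cannot fragment.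

**9 to 7, 3, 2 and 1.** The sulfonate S–O bond of 9 is traced back to the carbamate C–O bond of 7. The C–Si bond of 7 is then cut to give 3, the carbamoyl C–O bond of 3 to give 2, and one acetal bond of 2 to give 1. The carbamate is chosen because it directs metalation to the C–H between the two oxygens and can later be exchanged for the sulfonate in one flask. The gain is a symmetrical commodity diol. The forward steps demand mono-protection of 1 and lithiation only between the two oxygen groups, with the acetal intact.

**18 to 17, 16, 13, 12, 11 and 10.** The O–benzyl bond of 17 is cut to expose the nucleophilic oxygen last. Both acetal bonds of 17 are cut together to give 16. The C–O bond of the second phenol in 16 is traced to the C–Br bond of 13, the CH2OH of 13 to the aldehyde of 12, the benzyl ether of 12 to 11, and the C–Br bond of 11 to 10. Bromine marks the only position ortho to the free hydroxyl of 10 and so fixes where the second catechol oxygen goes. The temporary benzyl group keeps the two catechol oxygens distinct. Installing the two acetals in one operation on 16 saves a step. The forward sequence demands bromine–lithium exchange in the presence of a free alcohol and a final debenzylation that leaves the benzylic acetal untouched.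

## Other disconnections considered

**Alternative 1:** Here ring A is built, not bought.

- **Cut:** all ring A bonds not already present in the open-chain diazoketone A1 are removed. In A1 ring B is attached through its C6 oxygen to the terminal carbon of an enol ether and the benzylic oxygen is silylated. The two remaining ring carbons come from methoxyacetylene A2.
- **Forward key step:** light would trigger loss of the diazo nitrogen and the vinyl group would migrate (Wolff rearrangement) to give an aryloxy-substituted vinylketene. A2 would add across the ketene C=C bond in a (2+2) sense. The 4-vinylcyclobutenone would open (four electrons) and reclose (six electrons) to a cyclohexadienone that tautomerises to phenol A3.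
- **In its favour:**
  - The ketene carbon becomes C2' and arrives as a free hydroxyl, and the oxygenated alkyne carbon becomes C4' with its methyl ether in place.
  - The positions of all four substituents follow from connectivity, so no regiochemical choice is left open.
  - The benzannulation is a reaction class with a long record, which the chosen key step is not. On precedent the alternative is the better.
  - A3 carries three different oxygen states (free phenol, MOM ether, silyl ether), so the benzylic alcohol could be released alone with fluoride. One phenol instead of two would then compete with the primary alcohol, a small advantage over the chosen plan.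
- **Against it:**
  - A1 presupposes ring B as a complete salicylate, so the C1 carboxyl needs its own sequence.
  - The enol ether must be made from a phenol flanked by an ester, and diazo transfer must be done on a vinylogous ester.
  - The six-electron closure must bond to a carbon bearing a bulky aryloxy group.
  - A2 is volatile and unstable, and the ketene can be diverted by dimerisation or by the neighbouring ester.
- **Comparison:** On structure, both plans make the crowded bridge without a metal-catalysed coupling. On mechanism, the alternative is a pericyclic cascade with precedent for each event, while the chosen plan is a polar cascade in an untested combination. On step economy the chosen plan should be clearly shorter, because ring A comes from a commercial aldehyde and the C1 carboxyl is created during the coupling.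

**Alternative 2:** Ring A is folded from a masked triketone.

- **Cut:** the C1'–C6' bond of ring A, formed by intramolecular aldol condensation of a 1,3,5-triketone stored as the 4-pyranone A5. A5 derives from chelidonic acid A4 by reduction of both carboxyl groups to hydroxymethyl groups, tritylation of one, and attachment of ring B to the other by O-alkylation at an sp3 carbon.
- **Forward key step:** hot aqueous alkaline-earth hydroxide would open the pyranone. The methylene carrying the aryloxy group would add to the carbonyl at the far end of the chain, and dehydration would give the resorcinol-type ring of A6.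
- **In its favour:**
  - A4 is cheap and holds all seven carbons of ring A and its side chain.
  - Conversion of 2,6-disubstituted 4-pyranones into resorcinols is classical chemistry.
  - No organometallic or cryogenic step is needed.
  - The hindered aryl–oxygen bond is never formed by arylation, because the oxygen is alkylated before ring A exists.
  - On reagent cost, operational simplicity and precedent for the ring-forming event the alternative is equal or better.
- **Against it:**
  - The triketone has two nearly equivalent ends, one with the aryloxy and one with the trityloxy group. The aldol can close either way, and only a modest acidity difference favours A6.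
  - The strongly basic medium endangers the methyl ester. Once the C2' phenoxide exists next to the ether oxygen, a Smiles shift onto ring B becomes possible.
  - A6 has three free phenols, of which only the C4' hydroxyl must then be methylated.
- **Comparison:** On structure, the chosen plan has every oxygen of ring A differentiated from the start, while the alternative must differentiate them at the end. On mechanism, the alternative rests on thermodynamic aldol chemistry with two open selectivity questions, the chosen plan on one kinetic addition steered by the C2 alkoxy group. On step economy the two should be comparable: the short access to A5 is offset by the extra methylation and the likely isomer separation.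

**Alternative 3:** Ring B is built by cycloaddition onto the ring A fragment.

- **Cut:** ring B at C1–C2 and C5–C6, assembled by a (4+2) cycloaddition between the aryloxypropiolate A7, which already contains ring A and the ether oxygen, and the silyl ketene acetal diene A8.
- **Forward key step:** on heating, the terminal CH2 of A8 should bond to the alkyne carbon bearing the aryloxy group, and the acetal carbon to the carbon next to the ester. Loss of the methoxy group as its alcohol and desilylation would aromatise the adduct to salicylate A9, which differs from 24 only in its free C2 hydroxyl.
- **In its favour:**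
  - The polarities of diene and dienophile are matched, so the ester should end between the two oxygens.
  - Cycloaddition–aromatisation of oxygenated dienes with alkynoates is established chemistry. On precedent the alternative is better than the chosen plan.
  - One MOM group is saved.
  - A7 is reachable from 18 in two known operations and A8 in one, so the total count would be equal to or one step below that of the chosen route.
- **Against it:**
  - A7 is a donor–acceptor alkyne. The oxygen lone pair lowers its dienophilicity and the reacting carbon is shielded by a 2,6-disubstituted aryloxy group. The temperatures needed are ones at which A8 tends to isomerise or lose silicon.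
  - Making A7 exposes 18, with its two ortho-directing acetals, to alkyllithium.
  - Ring B is built on the ring A fragment, so the sequence is linear. The longest linear sequence would exceed the nine steps of the chosen plan, and 18 would be spent two steps before the uncertain event instead of in it.
- **Comparison:** On structure, both plans use 18 and reach the same triol 25. On mechanism, the alternative replaces an untested polar three-component coupling with a precedented but electronically and sterically reluctant cycloaddition. On step economy they are close: the alternative is slightly better in total count and worse in convergence.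

Key step: step 11

**Remarks before the steps**

- Check of structures: both coupling partners and the coupled product agree atom for atom with the target (oxygen pattern of ring A; methyl para to the ester on ring B), so no structure is corrected.
- Design changes: the phenol partner is deprotonated with KH before fluoride is added, so no O–H or bifluoride proton is available to the aryl anion. The phenol and the benzylic alcohol of ring A receive their MOM groups in one operation, which brings that fragment to six steps.
- Assumption: orcinol is used anhydrous (the commercial monohydrate is dried azeotropically before step 1).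

## Route

Step 1
Reactants: 1 orcinol (5-methylbenzene-1,3-diol)
Product: 2 3-(methoxymethoxy)-5-methylphenol
Conditions: MOMCl (1 equiv), iPr2NEt, THF–CH2Cl2, 0 °C to rt; 1 in excess
Reagents that add atoms: chloromethyl methyl ether (MOMCl), COCCl
Why: O-alkylation of one of two equivalent phenols with the chloromethyl ether (acetal formation); an excess of the symmetrical diol should favour the mono-ether, and the bis-ether and unreacted 1 are separable.

Step 2
Reactants: 2 3-(methoxymethoxy)-5-methylphenol
Product: 3 3-(methoxymethoxy)-5-methylphenyl N-isopropylcarbamate
Conditions: iPrNCO, Et3N (cat.), CH2Cl2, rt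
Reagents that add atoms: isopropyl isocyanate, CC(C)N=C=O
Why: Amine-catalysed addition of the phenol to the isocyanate (carbamoylation) should give the N–H carbamate, which after N-silylation is a strong ortho-director and can later be removed under mild base.

Step 3
Reactants: 3 3-(methoxymethoxy)-5-methylphenyl N-isopropylcarbamate
Product: 7 3-(methoxymethoxy)-5-methyl-2-(trimethylsilyl)phenyl N-isopropylcarbamate, via N-silyl carbamate 4 (not isolated), via aryllithium 5 (not isolated), via bis-silyl carbamate 6 (not isolated)
Conditions: TBSOTf, TMEDA, Et2O, 0 °C to rt; n-BuLi, TMEDA, −78 °C; TMSCl, −78 °C to rt; cold aq NaHSO4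
Reagents that add atoms: chlorotrimethylsilane (TMSCl), C[Si](C)(C)Cl
Why: Directed ortho-metalation: after in situ N-silylation the carbamate and the MOM ether both acidify the C–H between them, so lithiation should occur only there; C-silylation and hydrolysis of the labile N–Si bond should give 7, and −78 °C suppresses the anionic ortho-Fries shift.

Step 4
Reactants: 7 3-(methoxymethoxy)-5-methyl-2-(trimethylsilyl)phenyl N-isopropylcarbamate
Product: 9 3-(methoxymethoxy)-5-methyl-2-(trimethylsilyl)phenyl trifluoromethanesulfonate, via silylphenoxide 8 (not isolated)
Conditions: DBU, Et2NH, MeCN, 40 °C; then PhNTf2, rt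
Reagents that add atoms: N-phenylbis(trifluoromethanesulfonimide) (PhNTf2), O=S(=O)(N(c1ccccc1)S(=O)(=O)C(F)(F)F)C(F)(F)F
Why: E1cB cleavage of the N–H carbamate by DBU releases the phenoxide and isopropyl isocyanate, which Et2NH traps as a urea; O-sulfonylation in the same flask should give the ortho-silylaryl triflate without exposing the aryl–silicon bond to acid.

Step 5
Reactants: 10 2-hydroxy-5-methoxybenzaldehyde
Product: 11 3-bromo-2-hydroxy-5-methoxybenzaldehyde
Conditions: Br2, NaOAc, AcOH, rt
Reagents that add atoms: bromine, BrBr
Why: Electrophilic aromatic bromination; the free hydroxyl directs ortho and para, its para position holds the methoxy group and one ortho position the formyl group, so C3 is the only strongly activated site.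

Step 6
Reactants: 11 3-bromo-2-hydroxy-5-methoxybenzaldehyde
Product: 12 2-(benzyloxy)-3-bromo-5-methoxybenzaldehyde
Conditions: BnBr, K2CO3, DMF, 50 °C
Reagents that add atoms: benzyl bromide, BrCc1ccccc1
Why: Williamson etherification of the phenoxide; the benzyl group keeps this oxygen distinct from the one that will replace bromine.

Step 7
Reactants: 12 2-(benzyloxy)-3-bromo-5-methoxybenzaldehyde
Product: 13 [2-(benzyloxy)-3-bromo-5-methoxyphenyl]methanol
Conditions: NaBH4, MeOH–THF, 0 °C
Reagents that add atoms: none
Why: Hydride reduction of the aldehyde to the primary benzylic alcohol; aryl bromide and ethers are inert to NaBH4.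

Step 8
Reactants: 13 [2-(benzyloxy)-3-bromo-5-methoxyphenyl]methanol
Product: 16 2-(benzyloxy)-3-(hydroxymethyl)-5-methoxyphenol, via dilithio species 14 (not isolated), via aryl trimethoxyborate 15 (not isolated)
Conditions: n-BuLi (2.2 equiv), THF, −78 °C; B(OMe)3, −78 °C to rt; H2O2, aq NaOH, 0 °C
Reagents that add atoms: hydrogen peroxide, OO
Why: Deprotonation of the alcohol and bromine–lithium exchange give a dianion whose aryllithium is borylated; oxidative 1,2-shift of the aryl group from boron to oxygen (borylation–oxidation) should place the hydroxyl exactly where bromine stood.

Step 9
Reactants: 16 2-(benzyloxy)-3-(hydroxymethyl)-5-methoxyphenol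
Product: 17 2-(benzyloxy)-5-methoxy-1-(methoxymethoxy)-3-[(methoxymethoxy)methyl]benzene
Conditions: MOMCl (3 equiv), iPr2NEt, CH2Cl2, 0 °C to rt
Reagents that add atoms: chloromethyl methyl ether (MOMCl), COCCl
Why: Both the phenolic and the benzylic hydroxyl are alkylated by the chloromethyl ether under amine base (acetal formation), so one operation installs the two MOM groups needed in the coupling.

Step 10
Reactants: 17 2-(benzyloxy)-5-methoxy-1-(methoxymethoxy)-3-[(methoxymethoxy)methyl]benzene
Product: 18 4-methoxy-2-(methoxymethoxy)-6-[(methoxymethoxy)methyl]phenol
Conditions: H2 (1 atm), Pd/C, EtOAc, rt; stopped after one equivalent of H2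
Reagents that add atoms: none
Why: Hydrogenolysis of the aryl benzyl ether on palladium; the phenolic O–benzyl bond should cleave much faster than the benzylic acetal C–O bond of the electron-rich ring, especially in a non-protic, acid-free solvent with limited hydrogen uptake.

Step 11
Reactants: 18 4-methoxy-2-(methoxymethoxy)-6-[(methoxymethoxy)methyl]phenol; 9 3-(methoxymethoxy)-5-methyl-2-(trimethylsilyl)phenyl trifluoromethanesulfonate; 19 carbon dioxide
Product: 24 methyl 2-[4-methoxy-2-(methoxymethoxy)-6-[(methoxymethoxy)methyl]phenoxy]-6-(methoxymethoxy)-4-methylbenzoate, via potassium phenoxide 20 (not isolated), via aryne 21 (not isolated), via arylpotassium adduct 22 (not isolated), via potassium carboxylate 23 (not isolated)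
Conditions: KH (1.0 equiv), THF, 0 °C; 18-crown-6, KF, CO2 (1 atm), slow addition of 9 (1.5 equiv), 0 °C to rt; then MeI, DMF, rt
Reagents that add atoms: iodomethane (MeI), CI
Why: Proposed new method: KH turns 18 into phenoxide 20 with loss of hydrogen gas so that no O–H acid remains, and fluoride then attacks silicon in 9, triflate departs and aryne 21 forms with its triple bond between the future C1 and C6 of ring B. The inductively withdrawing MOM-oxy group on C2 distorts the aryne so that C6, the carbon remote from oxygen, is the more electrophilic one, and the crown-separated phenoxide adds there through an early transition state that tolerates its two ortho substituents, which leaves the charge on C1 beside oxygen (22). In aprotic THF saturated with CO2 this anion should be carboxylated to 23, and MeI, added once the aryne is spent, alkylates the carboxylate on oxygen to give 24. The closest known reaction types are the three-component coupling of arynes with amines or imines and CO2 and the addition of phenoxides to arynes followed by intramolecular acyl capture in xanthone synthesis; the new element is an oxygen nucleophile paired with external CO2. No ring is closed and no stereocenter is formed. The step needs regioselectivity (oxygen to C6, carbon to C1), secured by the C2 alkoxy group, and chemoselectivity (carboxylation of 22 instead of protonation), secured by the absence of proton donors, the CO2-saturated medium and the slow addition of 9. Because the benzylic oxygen of ring A is an acetal that does not leave as an anion, 20 has no easy path to an ortho-quinone methide, and reversible carbonate formation between 20 and CO2 should only lower the concentration of free phenoxide.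

Step 12
Reactants: 24 methyl 2-[4-methoxy-2-(methoxymethoxy)-6-[(methoxymethoxy)methyl]phenoxy]-6-(methoxymethoxy)-4-methylbenzoate
Product: 25 methyl 2-hydroxy-6-[2-hydroxy-6-(hydroxymethyl)-4-methoxyphenoxy]-4-methylbenzoate
Conditions: HCl (3 M in MeOH), MeOH, 40 °C
Reagents that add atoms: none
Why: Acid-catalysed acetal exchange with the solvent removes all three MOM groups as dimethoxymethane; methanol keeps the methyl ester unchanged and traps the oxocarbenium ions before they can alkylate ring A.

Step 13
Reactants: 25 methyl 2-hydroxy-6-[2-hydroxy-6-(hydroxymethyl)-4-methoxyphenoxy]-4-methylbenzoate; 26 palmitic acid (hexadecanoic acid)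
Product: 27 betaethrin E
Conditions: PPh3, DIAD, THF, 0 °C to rt
Reagents that add atoms: none
Why: Mitsunobu esterification: the betaine from PPh3 and DIAD is protonated by the carboxylic acid, only the primary alcohol forms an alkoxyphosphonium ion, and the carboxylate displaces it; the phenols are far less acidic than the acid and are not activated, and no base is present to start a Smiles shift.

## Compound list

1 | orcinol (5-methylbenzene-1,3-diol) | Cc1cc(O)cc(O)c1 | starting material
2 | 3-(methoxymethoxy)-5-methylphenol | COCOc1cc(C)cc(O)c1 | intermediate
3 | 3-(methoxymethoxy)-5-methylphenyl N-isopropylcarbamate | COCOc1cc(C)cc(OC(=O)NC(C)C)c1 | intermediate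
4 | 3-(methoxymethoxy)-5-methylphenyl N-(tert-butyldimethylsilyl)-N-isopropylcarbamate | COCOc1cc(C)cc(OC(=O)N(C(C)C)[Si](C)(C)C(C)(C)C)c1 | intermediate (not isolated)
5 | 2-lithio-3-(methoxymethoxy)-5-methylphenyl N-(tert-butyldimethylsilyl)-N-isopropylcarbamate | COCOc1cc(C)cc(OC(=O)N(C(C)C)[Si](C)(C)C(C)(C)C)c1[Li] | intermediate (not isolated)
6 | 3-(methoxymethoxy)-5-methyl-2-(trimethylsilyl)phenyl N-(tert-butyldimethylsilyl)-N-isopropylcarbamate | COCOc1cc(C)cc(OC(=O)N(C(C)C)[Si](C)(C)C(C)(C)C)c1[Si](C)(C)C | intermediate (not isolated)
7 | 3-(methoxymethoxy)-5-methyl-2-(trimethylsilyl)phenyl N-isopropylcarbamate | COCOc1cc(C)cc(OC(=O)NC(C)C)c1[Si](C)(C)C | intermediate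
8 | 3-(methoxymethoxy)-5-methyl-2-(trimethylsilyl)phenol, present as its DBU-H phenoxide | COCOc1cc(C)cc(O)c1[Si](C)(C)C | intermediate (not isolated)
9 | 3-(methoxymethoxy)-5-methyl-2-(trimethylsilyl)phenyl trifluoromethanesulfonate | Cc1cc(OCOC)c([Si](C)(C)C)c(OS(=O)(=O)C(F)(F)F)c1 | intermediate
10 | 2-hydroxy-5-methoxybenzaldehyde | COc1ccc(O)c(C=O)c1 | starting material
11 | 3-bromo-2-hydroxy-5-methoxybenzaldehyde | COc1cc(Br)c(O)c(C=O)c1 | intermediate
12 | 2-(benzyloxy)-3-bromo-5-methoxybenzaldehyde | COc1cc(Br)c(OCc2ccccc2)c(C=O)c1 | intermediate
13 | [2-(benzyloxy)-3-bromo-5-methoxyphenyl]methanol | COc1cc(Br)c(OCc2ccccc2)c(CO)c1 | intermediate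
14 | lithium [2-(benzyloxy)-3-lithio-5-methoxyphenyl]methanolate | COc1cc([Li])c(OCc2ccccc2)c(CO[Li])c1 | intermediate (not isolated)
15 | dilithium [2-(benzyloxy)-5-methoxy-3-(oxidomethyl)phenyl]trimethoxyborate | COc1cc([B-](OC)(OC)OC)c(OCc2ccccc2)c(C[O-])c1.[Li+].[Li+] | intermediate (not isolated)
16 | 2-(benzyloxy)-3-(hydroxymethyl)-5-methoxyphenol | COc1cc(O)c(OCc2ccccc2)c(CO)c1 | intermediate
17 | 2-(benzyloxy)-5-methoxy-1-(methoxymethoxy)-3-[(methoxymethoxy)methyl]benzene | COCOCc1cc(OC)cc(OCOC)c1OCc1ccccc1 | intermediate
18 | 4-methoxy-2-(methoxymethoxy)-6-[(methoxymethoxy)methyl]phenol | COCOCc1cc(OC)cc(OCOC)c1O | intermediate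
19 | carbon dioxide | O=C=O | starting material
20 | potassium 4-methoxy-2-(methoxymethoxy)-6-[(methoxymethoxy)methyl]phenoxide | COCOCc1cc(OC)cc(OCOC)c1[O-].[K+] | intermediate (not isolated)
21 | 3-(methoxymethoxy)-5-methylbenzyne (1,2-didehydro-3-(methoxymethoxy)-5-methylbenzene) | CC1=CC#CC(OCOC)=C1 | intermediate (not isolated)
22 | [2-[4-methoxy-2-(methoxymethoxy)-6-[(methoxymethoxy)methyl]phenoxy]-6-(methoxymethoxy)-4-methylphenyl]potassium | COCOCc1cc(OC)cc(OCOC)c1Oc1cc(C)cc(OCOC)c1[K] | intermediate (not isolated)
23 | potassium 2-[4-methoxy-2-(methoxymethoxy)-6-[(methoxymethoxy)methyl]phenoxy]-6-(methoxymethoxy)-4-methylbenzoate | COCOCc1cc(OC)cc(OCOC)c1Oc1cc(C)cc(OCOC)c1C(=O)[O-].[K+] | intermediate (not isolated)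
24 | methyl 2-[4-methoxy-2-(methoxymethoxy)-6-[(methoxymethoxy)methyl]phenoxy]-6-(methoxymethoxy)-4-methylbenzoate | COCOCc1cc(OC)cc(OCOC)c1Oc1cc(C)cc(OCOC)c1C(=O)OC | intermediate
25 | methyl 2-hydroxy-6-[2-hydroxy-6-(hydroxymethyl)-4-methoxyphenoxy]-4-methylbenzoate | COC(=O)c1c(O)cc(C)cc1Oc1c(O)cc(OC)cc1CO | intermediate
26 | palmitic acid (hexadecanoic acid) | CCCCCCCCCCCCCCCC(=O)O | starting material
27 | betaethrin E, methyl 2-[2-[(hexadecanoyloxy)methyl]-6-hydroxy-4-methoxyphenoxy]-6-hydroxy-4-methylbenzoate | CCCCCCCCCCCCCCCC(=O)OCc1cc(OC)cc(O)c1Oc1cc(C)cc(O)c1C(=O)OC | target

## Step count and least certain steps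

Total: 13 steps. Longest linear sequence: 9 steps (steps 5 to 13). The ring B branch is 4 steps (steps 1 to 4).

**Step 11 (key step, new method).**
- Most likely failures:
  - Protonation of the aryl anion outruns carboxylation, through traces of moisture in KF or crown ether or through intramolecular proton transfer from the benzylic methylene of ring A.
  - Binding of the phenoxide as its carbonate slows addition so much that the aryne is consumed by fluoride or by the product carboxylate.
  - The triflyl group is transferred from 9 to the phenoxide.
- Fallback with known chemistry, from 18 back to 24: purchased 3-fluoro-5-methylphenol F1 is converted with MOMCl and iPr2NEt into 1-fluoro-3-(methoxymethoxy)-5-methylbenzene F2. Lithiation between fluorine and the acetal (n-BuLi, THF, −78 °C) and quenching with DMF gives 2-fluoro-6-(methoxymethoxy)-4-methylbenzaldehyde F3. Nucleophilic aromatic substitution of the aldehyde-activated fluoride by 18 (Cs2CO3, DMF, 80 to 100 °C) gives 2-[4-methoxy-2-(methoxymethoxy)-6-[(methoxymethoxy)methyl]phenoxy]-6-(methoxymethoxy)-4-methylbenzaldehyde F4. Pinnick oxidation (NaClO2, NaH2PO4, 2-methyl-2-butene, t-BuOH–water) gives the acid 2-[4-methoxy-2-(methoxymethoxy)-6-[(methoxymethoxy)methyl]phenoxy]-6-(methoxymethoxy)-4-methylbenzoic acid F5. Methylation with MeI and K2CO3 in DMF returns to 24.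

**Step 3.**
- Most likely failures: attack of the silyl triflate on the aryl MOM acetal before N-silylation is complete, or warming that lets the lithiated carbamate undergo the ortho-Fries shift.
- Fallback from 2, returning at 8 and then 9: carbamoylation of 2 with ClCONEt2 and K2CO3 gives 3-(methoxymethoxy)-5-methylphenyl N,N-diethylcarbamate F6, which needs no N-silylation. Lithiation with s-BuLi and TMEDA at −78 °C and quenching with TMSCl gives 3-(methoxymethoxy)-5-methyl-2-(trimethylsilyl)phenyl N,N-diethylcarbamate F7. Reductive cleavage with LiAlH4 in THF gives phenol 8, here isolated, which is sulfonylated with PhNTf2 and Et3N to 9.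

**Step 10.**
- Most likely failure: over-reduction, that is hydrogenolytic loss of the benzylic acetal oxygen together with or after debenzylation.
- Fallback from 11, returning at 18, with a temporary group removed without hydrogen: allylation of 11 (allyl bromide, K2CO3, DMF) gives 2-(allyloxy)-3-bromo-5-methoxybenzaldehyde F8. NaBH4 reduction gives [2-(allyloxy)-3-bromo-5-methoxyphenyl]methanol F9. Lithiation, borylation and oxidation as in step 8, held at −78 °C until the borate is added, give 2-(allyloxy)-3-(hydroxymethyl)-5-methoxyphenol F10. Double MOM protection gives 2-(allyloxy)-5-methoxy-1-(methoxymethoxy)-3-[(methoxymethoxy)methyl]benzene F11. Deallylation with catalytic Pd(PPh3)4 and morpholine in THF gives 18.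

**Step 13.**
- Most likely failures: loss of chemoselectivity, either O-alkylation of a phenol by the alkoxyphosphonium ion (oligomer formation) or acyl transfer to a phenol.
- Fallback from 25 directly to 27: enzymatic transesterification with vinyl palmitate and immobilised Candida antarctica lipase B in t-BuOMe–THF at 40 °C. The enzyme acylates primary alcohols and leaves phenols alone, and no new compound is made.

## Further compounds

F1 | step 11 | 3-fluoro-5-methylphenol (purchased) | Cc1cc(O)cc(F)c1
F2 | step 11 | 1-fluoro-3-(methoxymethoxy)-5-methylbenzene | COCOc1cc(C)cc(F)c1
F3 | step 11 | 2-fluoro-6-(methoxymethoxy)-4-methylbenzaldehyde | COCOc1cc(C)cc(F)c1C=O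
F4 | step 11 | 2-[4-methoxy-2-(methoxymethoxy)-6-[(methoxymethoxy)methyl]phenoxy]-6-(methoxymethoxy)-4-methylbenzaldehyde | COCOCc1cc(OC)cc(OCOC)c1Oc1cc(C)cc(OCOC)c1C=O
F5 | step 11 | 2-[4-methoxy-2-(methoxymethoxy)-6-[(methoxymethoxy)methyl]phenoxy]-6-(methoxymethoxy)-4-methylbenzoic acid | COCOCc1cc(OC)cc(OCOC)c1Oc1cc(C)cc(OCOC)c1C(=O)O
F6 | step 3 | 3-(methoxymethoxy)-5-methylphenyl N,N-diethylcarbamate | CCN(CC)C(=O)Oc1cc(C)cc(OCOC)c1
F7 | step 3 | 3-(methoxymethoxy)-5-methyl-2-(trimethylsilyl)phenyl N,N-diethylcarbamate | CCN(CC)C(=O)Oc1cc(C)cc(OCOC)c1[Si](C)(C)C
F8 | step 10 | 2-(allyloxy)-3-bromo-5-methoxybenzaldehyde | COc1cc(Br)c(OCC=C)c(C=O)c1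
F9 | step 10 | [2-(allyloxy)-3-bromo-5-methoxyphenyl]methanol | COc1cc(Br)c(OCC=C)c(CO)c1
F10 | step 10 | 2-(allyloxy)-3-(hydroxymethyl)-5-methoxyphenol | COc1cc(O)c(OCC=C)c(CO)c1
F11 | step 10 | 2-(allyloxy)-5-methoxy-1-(methoxymethoxy)-3-[(methoxymethoxy)methyl]benzene | COCOCc1cc(OC)cc(OCOC)c1OCC=C
F0 | step 13 | none | none
A1 | alternative 1 | methyl 2-{[(1E)-2-{[(tert-butyldimethylsilyl)oxy]methyl}-4-diazo-3-oxobut-1-en-1-yl]oxy}-6-(methoxymethoxy)-4-methylbenzoate | COC(=O)c1c(OCOC)cc(C)cc1O/C=C(\CO[Si](C)(C)C(C)(C)C)C(=O)C=[N+]=[N-]
A2 | alternative 1 | methoxyacetylene (methoxyethyne) | COC#C
A3 | alternative 1 | methyl 2-[2-{[(tert-butyldimethylsilyl)oxy]methyl}-6-hydroxy-4-methoxyphenoxy]-6-(methoxymethoxy)-4-methylbenzoate | COC(=O)c1c(OCOC)cc(C)cc1Oc1c(O)cc(OC)cc1CO[Si](C)(C)C(C)(C)C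
A4 | alternative 2 | chelidonic acid (4-oxo-4H-pyran-2,6-dicarboxylic acid) | O=C(O)c1cc(=O)cc(C(=O)O)o1
A5 | alternative 2 | methyl 2-hydroxy-4-methyl-6-{[4-oxo-6-(trityloxymethyl)-4H-pyran-2-yl]methoxy}benzoate | COC(=O)c1c(O)cc(C)cc1OCc1cc(=O)cc(COC(c2ccccc2)(c2ccccc2)c2ccccc2)o1
A6 | alternative 2 | methyl 2-[2,4-dihydroxy-6-(trityloxymethyl)phenoxy]-6-hydroxy-4-methylbenzoate | COC(=O)c1c(O)cc(C)cc1Oc1c(O)cc(O)cc1COC(c1ccccc1)(c1ccccc1)c1ccccc1
A7 | alternative 3 | methyl 3-[4-methoxy-2-(methoxymethoxy)-6-[(methoxymethoxy)methyl]phenoxy]prop-2-ynoate | COC(=O)C#COc1c(COCOC)cc(OC)cc1OCOC
A8 | alternative 3 | (1Z)-1-methoxy-3-methyl-1-(trimethylsilyloxy)buta-1,3-diene | C=C(C)/C=C(/OC)O[Si](C)(C)C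
A9 | alternative 3 | methyl 2-hydroxy-6-[4-methoxy-2-(methoxymethoxy)-6-[(methoxymethoxy)methyl]phenoxy]-4-methylbenzoate | COC(=O)c1c(O)cc(C)cc1Oc1c(COCOC)cc(OC)cc1OCOC
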